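**Retrosynthetic overview**

1. Lepadin H ⇒ N-Boc, 5′-O-TBS amino alcohol: late Yamaguchi acylation of the C3 hydroxyl with (2E,4E)-octa-2,4-dienoic acid, then one acid step removes Boc and TBS.
2. That cis-decahydroquinoline ⇒ a sulfur-bridged tricycle: one Raney Ni/H2 operation turns a C2–CH2–S–C7 bridge into the C2 methyl group and C7H2, a C4 dithiolane into C4H2, and saturates C6=C7.
3. Key disconnection C8–C8a plus C4a–C5: a type 2 intramolecular Diels–Alder reaction of a 2-thio-1,3-diene (C5–C8, already carrying the whole C5 side chain) onto the C4a=C8a bond of an N-Boc-2,3-dihydro-4-pyridone; the piperidine ring is made first (from the L-serine-derived aldehyde), the carbocycle second.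
4. Enabling feature: in the target the C2 methyl carbon and C8 are cis substituents on C2 and C8a, the two ring carbons flanking N1 (1,3-diaxial in an N-acylpiperidine). A sulfur atom can therefore tie the methyl carbon to C7, and the temporary seven-membered ring N1–C2–CH2–S–C7–C8–C8a permits only one regiochemistry, one π-face and the endo mode before it is erased by hydrogenolysis.
5. Side chain: the C5′ carbinol comes from (R)-2-propyloxirane; the (E)-enyne diene precursor from a B-alkyl Suzuki coupling.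

Key step: step 13

Remark: intermediates are described with the locants of the target (N1, C2, C3, C4, C4a, C5–C8, C8a; side chain C1′–C8′); C3 is assumed to be configurationally stable as its benzyl ether under the near-neutral conditions of steps 3–5.

**Route**

Step 1
Reactants: 1 tert-butyl (4S)-4-formyl-2,2-dimethyl-1,3-oxazolidine-3-carboxylate
Product: 2 tert-butyl (4S)-4-[(1S)-2-ethoxy-1-hydroxyprop-2-en-1-yl]-2,2-dimethyl-1,3-oxazolidine-3-carboxylate
Conditions: CH2=CHOEt, t-BuLi, THF, −78 → 0 °C; then 1, −78 °C; aq. NaHCO3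
Reagents that add atoms: ethyl vinyl ether C=COCC
Why: Felkin–Anh (non-chelated) 1,2-addition of the acyl-anion equivalent 1-ethoxyvinyllithium to the α-amino aldehyde should set C3 anti to the nitrogen-bearing C2, as organolithium reagents generally do with this aldehyde.

Step 2
Reactants: 2 tert-butyl (4S)-4-[(1S)-2-ethoxy-1-hydroxyprop-2-en-1-yl]-2,2-dimethyl-1,3-oxazolidine-3-carboxylate
Product: 4 tert-butyl (4S)-4-[(1S)-1-(benzyloxy)-2-oxopropyl]-2,2-dimethyl-1,3-oxazolidine-3-carboxylate, via benzyl ether 3 (not isolated)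
Conditions: NaH, BnBr, n-Bu4NI (cat.), THF, 0 °C → rt; then (CO2H)2 (0.1 M aq.), THF, rt
Reagents that add atoms: benzyl bromide BrCc1ccccc1; water O
Why: Williamson O-benzylation before the ketone exists, then mild acid hydrolysis of the enol ether, should unmask the methyl ketone without touching C2 or C3 and with the N,O-acetonide and Boc group intact.

Step 3
Reactants: 4 tert-butyl (4S)-4-[(1S)-1-(benzyloxy)-2-oxopropyl]-2,2-dimethyl-1,3-oxazolidine-3-carboxylate
Product: 5 tert-butyl (4S)-4-[(1S,3E)-1-(benzyloxy)-4-(dimethylamino)-2-oxobut-3-en-1-yl]-2,2-dimethyl-1,3-oxazolidine-3-carboxylate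
Conditions: t-BuOCH(NMe2)2, PhMe, 60 °C
Reagents that add atoms: tert-butoxybis(dimethylamino)methane CN(C)C(OC(C)(C)C)N(C)C
Why: aminomethylenation (enaminone formation) can occur only at the CH3 group of the ketone, which supplies C4a and C8a as an E-configured vinylogous amide.

Step 4
Reactants: 5 tert-butyl (4S)-4-[(1S,3E)-1-(benzyloxy)-4-(dimethylamino)-2-oxobut-3-en-1-yl]-2,2-dimethyl-1,3-oxazolidine-3-carboxylate
Product: 7 (2S,3S)-3-(benzyloxy)-2-(hydroxymethyl)-2,3-dihydropyridin-4(1H)-one, via amino alcohol 6 (not isolated)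
Conditions: TFA/CH2Cl2 (1:1), 0 °C → rt; evaporate; K2CO3, MeOH/H2O, rt
Reagents that add atoms: none
Why: acidolysis of Boc and the N,O-acetonide frees the amine, which after neutralisation should close the ring by 6-endo addition–elimination at the enaminone β-carbon (vinylogous transamidation, the established route from amino-acid-derived enaminones to 2,3-dihydro-4-pyridones), C2 and C3 being untouched.

Step 5
Reactants: 7 (2S,3S)-3-(benzyloxy)-2-(hydroxymethyl)-2,3-dihydropyridin-4(1H)-one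
Product: 8 S-{[(2R,3S)-3-(benzyloxy)-4-oxo-1,2,3,4-tetrahydropyridin-2-yl]methyl} ethanethioate
Conditions: PPh3, DIAD, AcSH, THF, 0 °C → rt
Reagents that add atoms: thioacetic acid CC(=O)S
Why: Mitsunobu thioesterification of the primary alcohol should be selective because the vinylogous amide N–H is far too weakly acidic to compete with thioacetic acid, and no stereocentre reacts.

Step 6
Reactants: 9 (R)-2-propyloxirane
Product: 10 (R)-oct-7-en-4-ol
Conditions: allylMgBr, CuI (10 mol %), THF, −30 → 0 °C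
Reagents that add atoms: allylmagnesium bromide C=CC[Mg]Br
Why: copper-catalysed Grignard opening of the terminal epoxide at its CH2 carbon leaves the future C5′ stereocentre untouched.

Step 7
Reactants: 10 (R)-oct-7-en-4-ol
Product: 11 (R)-tert-butyldimethyl(oct-7-en-4-yloxy)silane
Conditions: TBSCl, imidazole, DMF, rt
Reagents that add atoms: tert-butyldimethylsilyl chloride CC(C)(C)[Si](C)(C)Cl
Why: routine silylation of the secondary alcohol gives a group that survives every step up to the final acid treatment.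

Step 8
Reactants: 12 (E)-1,2-dichloroethene
Product: 13 (E)-(4-chlorobut-3-en-1-yn-1-yl)trimethylsilane
Conditions: HC≡CSiMe3, Pd(PPh3)4 (5 mol %), CuI (10 mol %), n-BuNH2, Et2O, rt (12 in fivefold excess)
Reagents that add atoms: ethynyltrimethylsilane C#C[Si](C)(C)C
Why: Sonogashira mono-coupling of the excess E-dihalide proceeds with retention of alkene geometry and leaves one C–Cl bond for the next coupling.

Step 9
Reactants: 11 (R)-tert-butyldimethyl(oct-7-en-4-yloxy)silane; 13 (E)-(4-chlorobut-3-en-1-yn-1-yl)trimethylsilane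
Product: 15 tert-butyldimethyl{[(4R,9E)-12-(trimethylsilyl)dodec-9-en-11-yn-4-yl]oxy}silane, via alkylborane 14 (not isolated)
Conditions: 9-BBN, THF, rt; then 13, Pd(OAc)2 (3 mol %), SPhos (6 mol %), K3PO4 (3 M aq.), THF, 60 °C
Reagents that add atoms: none
Why: anti-Markovnikov hydroboration followed by B-alkyl Suzuki–Miyaura coupling with the alkenyl chloride joins C1′ to C5 with retention of the E geometry.

Step 10
Reactants: 15 tert-butyldimethyl{[(4R,9E)-12-(trimethylsilyl)dodec-9-en-11-yn-4-yl]oxy}silane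
Product: 16 tert-butyl{[(4R,9E)-dodec-9-en-11-yn-4-yl]oxy}dimethylsilane
Conditions: K2CO3 (cat.), MeOH, rt
Reagents that add atoms: none
Why: base-catalysed methanolysis cleaves only the alkynyl C–Si bond and leaves the TBS ether alone.

Step 11
Reactants: 8 S-{[(2R,3S)-3-(benzyloxy)-4-oxo-1,2,3,4-tetrahydropyridin-2-yl]methyl} ethanethioate; 16 tert-butyl{[(4R,9E)-dodec-9-en-11-yn-4-yl]oxy}dimethylsilane
Product: 18 (2R,3S)-3-(benzyloxy)-2-[({(3E,9R)-9-[(tert-butyldimethylsilyl)oxy]dodeca-1,3-dien-2-yl}sulfanyl)methyl]-2,3-dihydropyridin-4(1H)-one, via thiol 17 (not isolated)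
Conditions: NH3 (7 M in MeOH), degassed, 0 °C; evaporate; then 16, Tp*Rh(PPh3)2 (3 mol %), ClCH2CH2Cl/PhMe (1:1), rt
Reagents that add atoms: none
Why: ammonolysis frees the thiol and rhodium-catalysed Markovnikov (branched) hydrothiolation of the terminal alkyne should place sulfur on C7 and leave the E-alkene intact, the N–H vinylogous amide at this stage not being a Michael acceptor for the thiol.

Step 12
Reactants: 18 (2R,3S)-3-(benzyloxy)-2-[({(3E,9R)-9-[(tert-butyldimethylsilyl)oxy]dodeca-1,3-dien-2-yl}sulfanyl)methyl]-2,3-dihydropyridin-4(1H)-one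
Product: 19 tert-butyl (2R,3S)-3-(benzyloxy)-2-[({(3E,9R)-9-[(tert-butyldimethylsilyl)oxy]dodeca-1,3-dien-2-yl}sulfanyl)methyl]-4-oxo-3,4-dihydropyridine-1(2H)-carboxylate
Conditions: Boc2O, DMAP (20 mol %), MeCN, 0 °C; used at once
Reagents that add atoms: di-tert-butyl dicarbonate CC(C)(C)OC(=O)OC(=O)OC(C)(C)C
Why: DMAP-catalysed N-acylation turns the vinylogous amide into a vinylogous imide, which activates C8a=C4a as a dienophile and, through A1,3 strain, forces the C2 side arm axial over the ring.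

Step 13
Reactants: 19 tert-butyl (2R,3S)-3-(benzyloxy)-2-[({(3E,9R)-9-[(tert-butyldimethylsilyl)oxy]dodeca-1,3-dien-2-yl}sulfanyl)methyl]-4-oxo-3,4-dihydropyridine-1(2H)-carboxylate
Product: 20 sulfur-bridged cycloadduct: tert-butyl 3-(benzyloxy)-5-{(5R)-5-[(tert-butyldimethylsilyl)oxy]octyl}-4-oxo-3,4,4a,5,8,8a-hexahydroquinoline-1(2H)-carboxylate whose C2 and C7 are joined by a CH2–S bridge (CH2 on C2 and S on C7; C6=C7 double bond; H-2, H-4a, H-5, H-8a and the 3-benzyloxy group all on the face opposite to the bridge)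
Conditions: PhMe (5 mM), BHT (cat.), 90 °C
Reagents that add atoms: none
Why: Proposed new method: on warming, the tethered 2-alkylthio-1,3-diene should add across the C8a=C4a bond of the N-Boc vinylogous imide in an asynchronous concerted [4+2] cycloaddition in which the C8–C8a bond leads (largest HOMO coefficient of the thiodiene on its CH2 terminus C8, largest LUMO coefficient of the dienophile on C8a, β to the C4 carbonyl), the closest known reaction type being the type 2 intramolecular Diels–Alder reaction of 2-substituted dienes linked through a removable four-atom heteroatom tether to an enone, which gives bicyclo[4.3.1]decene bridgehead alkenes. Two rings close: the six-membered carbocycle C4a–C5–C6=C7–C8–C8a by the [4+2] event itself, and the seven-membered ring N1–C2–CH2–S–C7–C8–C8a by the 1,3-bridged (type 2) mode, its C6=C7 alkene starting at the bridgehead C7 but being trans only within a nine-membered ring. C8a is set by the tether, because A1,3 strain with N-Boc holds the C2 arm axial so that the diene reaches only the ring face syn to C2 (2,8a-cis); C4a follows from suprafacial addition (cis ring fusion); C5 follows from the E geometry of C5=C6 together with the endo orientation (diene stacked over the heterocycle), the only one that the C2-to-C7 tether allows, which places the side chain cis to C4. The step needs regioselectivity (C8 to C8a and not to C4a), a single π-face and endo selectivity, and all three are imposed by the short tether and reinforced by the polarity match, while the trans C3 benzyloxy group lies on the opposite face. No stereocentre already present (C2, C3, C5′) is touched.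

Step 14
Reactants: 20 sulfur-bridged cycloadduct
Product: 21 C4 1,3-dithiolane of 20 (4-spiro-1,3-dithiolane in place of the ketone, all else unchanged)
Conditions: HS(CH2)2SH, Zn(OTf)2, CH2Cl2, rt
Reagents that add atoms: ethane-1,2-dithiol SCCS
Why: mild Lewis-acid thioketalisation of the C4 ketone prepares its reductive removal, and any thiol exchange at the vinyl sulfide is harmless because all sulfur-bearing products converge in step 15.

Step 15
Reactants: 21 C4 1,3-dithiolane of 20
Product: 23 tert-butyl (2S,3R,4aS,5S,8aR)-5-{(5R)-5-[(tert-butyldimethylsilyl)oxy]octyl}-3-hydroxy-2-methyloctahydroquinoline-1(2H)-carboxylate, via saturated benzyl ether 22 (not isolated)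
Conditions: Raney Ni (W-2), H2 (1 atm), EtOH, 60 °C; then Pd(OH)2/C, H2 (1 atm), EtOH, rt
Reagents that add atoms: none
Why: Raney-nickel hydrogenolysis should cleave all six C–S bonds (C4 becomes CH2, the C2 arm becomes the methyl group, C7 loses sulfur) and saturate C6=C7 without touching a stereocentre, after which palladium-catalysed hydrogenolysis removes the benzyl ether.

Step 16
Reactants: 24 (E)-hex-2-enal
Product: 25 (2E,4E)-octa-2,4-dienoic acid
Conditions: CH2(CO2H)2, pyridine, piperidine (cat.), 90 °C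
Reagents that add atoms: malonic acid OC(=O)CC(=O)O
Why: Doebner–Knoevenagel condensation with decarboxylation gives the 2E acid and keeps the existing E alkene.

Step 17
Reactants: 23 tert-butyl (2S,3R,4aS,5S,8aR)-5-{(5R)-5-[(tert-butyldimethylsilyl)oxy]octyl}-3-hydroxy-2-methyloctahydroquinoline-1(2H)-carboxylate; 25 (2E,4E)-octa-2,4-dienoic acid
Product: 27 tert-butyl (2S,3R,4aS,5S,8aR)-5-{(5R)-5-[(tert-butyldimethylsilyl)oxy]octyl}-2-methyl-3-{[(2E,4E)-octa-2,4-dienoyl]oxy}octahydroquinoline-1(2H)-carboxylate, via mixed anhydride 26 (not isolated)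
Conditions: 25, 2,4,6-Cl3C6H2COCl, Et3N, PhMe, rt; then 23, DMAP, PhMe, rt
Reagents that add atoms: none
Why: Yamaguchi esterification acylates the only free hydroxyl (C3) with retention of configuration, nitrogen being blocked as its carbamate and C5′–O as its silyl ether.

Step 18
Reactants: 27 tert-butyl (2S,3R,4aS,5S,8aR)-5-{(5R)-5-[(tert-butyldimethylsilyl)oxy]octyl}-2-methyl-3-{[(2E,4E)-octa-2,4-dienoyl]oxy}octahydroquinoline-1(2H)-carboxylate
Product: 28 lepadin H, (2S,3R,4aS,5S,8aR)-5-[(5R)-5-hydroxyoctyl]-2-methyldecahydroquinolin-3-yl (2E,4E)-octa-2,4-dienoate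
Conditions: TFA/CH2Cl2/H2O (10:10:1), 0 °C → rt; aq. NaHCO3
Reagents that add atoms: none
Why: acidolysis removes the Boc group and the TBS ether in one operation, the dienoate being stable to acid and the protonated amine unable to take part in O-to-N acyl transfer.

**Compound list**

1 | tert-butyl (4S)-4-formyl-2,2-dimethyl-1,3-oxazolidine-3-carboxylate | O=C[C@@H]1COC(C)(C)N1C(=O)OC(C)(C)C | starting material
2 | tert-butyl (4S)-4-[(1S)-2-ethoxy-1-hydroxyprop-2-en-1-yl]-2,2-dimethyl-1,3-oxazolidine-3-carboxylate | CCOC(=C)[C@@H](O)[C@@H]1COC(C)(C)N1C(=O)OC(C)(C)C | intermediate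
3 | tert-butyl (4S)-4-[(1S)-1-(benzyloxy)-2-ethoxyprop-2-en-1-yl]-2,2-dimethyl-1,3-oxazolidine-3-carboxylate | CCOC(=C)[C@@H](OCc2ccccc2)[C@@H]1COC(C)(C)N1C(=O)OC(C)(C)C | intermediate
4 | tert-butyl (4S)-4-[(1S)-1-(benzyloxy)-2-oxopropyl]-2,2-dimethyl-1,3-oxazolidine-3-carboxylate | CC(=O)[C@@H](OCc2ccccc2)[C@@H]1COC(C)(C)N1C(=O)OC(C)(C)C | intermediate
5 | tert-butyl (4S)-4-[(1S,3E)-1-(benzyloxy)-4-(dimethylamino)-2-oxobut-3-en-1-yl]-2,2-dimethyl-1,3-oxazolidine-3-carboxylate | CN(C)/C=C/C(=O)[C@@H](OCc2ccccc2)[C@@H]1COC(C)(C)N1C(=O)OC(C)(C)C | intermediate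
6 | (1E,4S,5S)-5-amino-4-(benzyloxy)-1-(dimethylamino)-6-hydroxyhex-1-en-3-one | CN(C)/C=C/C(=O)[C@@H](OCc1ccccc1)[C@@H](N)CO | intermediate
7 | (2S,3S)-3-(benzyloxy)-2-(hydroxymethyl)-2,3-dihydropyridin-4(1H)-one | O=C1C=CN[C@@H](CO)[C@@H]1OCc2ccccc2 | intermediate
8 | S-{[(2R,3S)-3-(benzyloxy)-4-oxo-1,2,3,4-tetrahydropyridin-2-yl]methyl} ethanethioate | O=C1C=CN[C@@H](CSC(C)=O)[C@@H]1OCc2ccccc2 | intermediate
9 | (R)-2-propyloxirane | CCC[C@@H]1CO1 | starting material
10 | (R)-oct-7-en-4-ol | C=CCC[C@H](O)CCC | intermediate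
11 | (R)-tert-butyldimethyl(oct-7-en-4-yloxy)silane | C=CCC[C@H](O[Si](C)(C)C(C)(C)C)CCC | intermediate
12 | (E)-1,2-dichloroethene | Cl/C=C/Cl | starting material
13 | (E)-(4-chlorobut-3-en-1-yn-1-yl)trimethylsilane | C[Si](C)(C)C#C/C=C/Cl | intermediate
14 | 9-{(5R)-5-[(tert-butyldimethylsilyl)oxy]octyl}-9-borabicyclo[3.3.1]nonane | CCC[C@@H](O[Si](C)(C)C(C)(C)C)CCCCB1C2CCCC1CCC2 | intermediate
15 | tert-butyldimethyl{[(4R,9E)-12-(trimethylsilyl)dodec-9-en-11-yn-4-yl]oxy}silane | C[Si](C)(C)C#C/C=C/CCCC[C@H](O[Si](C)(C)C(C)(C)C)CCC | intermediate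
16 | tert-butyl{[(4R,9E)-dodec-9-en-11-yn-4-yl]oxy}dimethylsilane | C#C/C=C/CCCC[C@H](O[Si](C)(C)C(C)(C)C)CCC | intermediate
17 | (2R,3S)-3-(benzyloxy)-2-(sulfanylmethyl)-2,3-dihydropyridin-4(1H)-one | O=C1C=CN[C@@H](CS)[C@@H]1OCc2ccccc2 | intermediate
18 | (2R,3S)-3-(benzyloxy)-2-[({(3E,9R)-9-[(tert-butyldimethylsilyl)oxy]dodeca-1,3-dien-2-yl}sulfanyl)methyl]-2,3-dihydropyridin-4(1H)-one | O=C1C=CN[C@@H](CSC(=C)/C=C/CCCC[C@H](O[Si](C)(C)C(C)(C)C)CCC)[C@@H]1OCc2ccccc2 | intermediate
19 | tert-butyl (2R,3S)-3-(benzyloxy)-2-[({(3E,9R)-9-[(tert-butyldimethylsilyl)oxy]dodeca-1,3-dien-2-yl}sulfanyl)methyl]-4-oxo-3,4-dihydropyridine-1(2H)-carboxylate | CC(C)(C)OC(=O)N1C=CC(=O)[C@@H](OCc2ccccc2)[C@@H]1CSC(=C)/C=C/CCCC[C@H](O[Si](C)(C)C(C)(C)C)CCC | intermediate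
20 | sulfur-bridged cycloadduct: N-Boc 3-(benzyloxy)-5-[(5R)-5-(TBS-oxy)octyl]-4-oxo-hexahydroquinoline with a C2–CH2–S–C7 bridge and a C6=C7 double bond; H-2, H-4a, H-5, H-8a and 3-OBn on the face opposite to the bridge | C(c1ccccc1)O[C@@H]2C(=O)[C@H]3[C@@H](CCCC[C@H](O[Si](C)(C)C(C)(C)C)CCC)C=C4C[C@H]3N(C(=O)OC(C)(C)C)[C@H]2CS4 | intermediate
21 | C4 spiro-1,3-dithiolane of 20 | C(c1ccccc1)O[C@@H]2C5(SCCS5)[C@H]3[C@@H](CCCC[C@H](O[Si](C)(C)C(C)(C)C)CCC)C=C4C[C@H]3N(C(=O)OC(C)(C)C)[C@H]2CS4 | intermediate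
22 | tert-butyl (2S,3R,4aS,5S,8aR)-3-(benzyloxy)-5-{(5R)-5-[(tert-butyldimethylsilyl)oxy]octyl}-2-methyloctahydroquinoline-1(2H)-carboxylate | C(c1ccccc1)O[C@@H]2C[C@H]3[C@@H](CCCC[C@H](O[Si](C)(C)C(C)(C)C)CCC)CCC[C@H]3N(C(=O)OC(C)(C)C)[C@H]2C | intermediate
23 | tert-butyl (2S,3R,4aS,5S,8aR)-5-{(5R)-5-[(tert-butyldimethylsilyl)oxy]octyl}-3-hydroxy-2-methyloctahydroquinoline-1(2H)-carboxylate | O[C@@H]1C[C@H]2[C@@H](CCCC[C@H](O[Si](C)(C)C(C)(C)C)CCC)CCC[C@H]2N(C(=O)OC(C)(C)C)[C@H]1C | intermediate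
24 | (E)-hex-2-enal | CCC/C=C/C=O | starting material
25 | (2E,4E)-octa-2,4-dienoic acid | CCC/C=C/C=C/C(=O)O | intermediate
26 | (2E,4E)-octa-2,4-dienoic 2,4,6-trichlorobenzoic anhydride | CCC/C=C/C=C/C(=O)OC(=O)c1c(Cl)cc(Cl)cc1Cl | intermediate
27 | tert-butyl (2S,3R,4aS,5S,8aR)-5-{(5R)-5-[(tert-butyldimethylsilyl)oxy]octyl}-2-methyl-3-{[(2E,4E)-octa-2,4-dienoyl]oxy}octahydroquinoline-1(2H)-carboxylate | CCC/C=C/C=C/C(=O)O[C@@H]1C[C@H]2[C@@H](CCCC[C@H](O[Si](C)(C)C(C)(C)C)CCC)CCC[C@H]2N(C(=O)OC(C)(C)C)[C@H]1C | intermediate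
28 | lepadin H, (2S,3R,4aS,5S,8aR)-5-[(5R)-5-hydroxyoctyl]-2-methyldecahydroquinolin-3-yl (2E,4E)-octa-2,4-dienoate | CCC/C=C/C=C/C(=O)O[C@@H]1C[C@H]2[C@@H](CCCC[C@H](O)CCC)CCC[C@H]2N[C@H]1C | target

**Step count**

Total: 18 steps. Longest linear sequence: 12 steps (steps 1–5, 11–15, 17 and 18, from compound 1).

**Steps most likely to fail**

Step 13 (carries the label "Proposed new method:"). The bridged transition state may not be reached before the thiodiene polymerises or the Boc group is lost thermally. The fallback is a stepwise anionic annulation with known reactions; it sets out from 8 and 16 and returns at 23. Thioacetate 8 is cleaved to thiol 17 (NH3, MeOH) and S-methylated (MeI) to (2R,3S)-3-(benzyloxy)-2-[(methylsulfanyl)methyl]-2,3-dihydropyridin-4(1H)-one F1. N-Acylation (Boc2O, DMAP) gives tert-butyl (2R,3S)-3-(benzyloxy)-2-[(methylsulfanyl)methyl]-4-oxo-3,4-dihydropyridine-1(2H)-carboxylate F2. Enyne 16 is hydrated at its terminal alkyne (Ph3PAuNTf2, wet dioxane) to (3E,9R)-9-[(tert-butyldimethylsilyl)oxy]dodec-3-en-2-one F3. F3, deprotonated at its methyl group (LDA, THF, −78 °C), should add to F2 in a double Michael reaction. The first addition goes to C8a, axially and cis to the C2 arm, as organocopper reagents add to N-acyl-2,3-dihydro-4-pyridones; the second, reversible addition goes from C4a to C5 through a chair with the side chain equatorial. The product is the cis-fused N-Boc 3-(benzyloxy)-2-[(methylsulfanyl)methyl]-5-[(5R)-5-(TBS-oxy)octyl]octahydroquinoline-4,7-dione F4. Both ketones are thioketalised to the 4,7-bis(1,3-dithiolane) F5. Under the conditions of step 15, F5 loses all five sulfur atoms (the S-methyl arm becomes the C2 methyl group) and the benzyl group and rejoins the route at 23.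

Step 11. Markovnikov regiocontrol may be lost in the hydrothiolation (linear vinyl sulfides), or the catalyst may be deactivated by the thiol and the vinylogous amide. The fallback fixes the C–S bond by cross-coupling; it sets out from 16 and returns at 18. Bromoboration of 16 with B-bromo-9-BBN gives the alkenylborane 9-[(1Z,3E,9R)-2-bromo-9-(TBS-oxy)dodeca-1,3-dien-1-yl]-9-borabicyclo[3.3.1]nonane F6. Protonolysis (AcOH) gives tert-butyl{[(4R,9E)-11-bromododeca-9,11-dien-4-yl]oxy}dimethylsilane F7. F7 is joined to thiol 17 (from 8) by palladium-catalysed C–S coupling (Pd2(dba)3, Xantphos, i-Pr2NEt, dioxane, 80 °C) to give 18.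

Step 14. Thioketal formation at the hindered, α-alkoxy C4 ketone may stay incomplete, or Boc or TBS may be lost to the Lewis acid first. The fallback replaces carbonyl addition of the dithiol by a radical deoxygenation; it sets out from 20 and returns at 23. Reduction of 20 (NaBH4, MeOH) gives the C4 alcohol of the cycloadduct F8 (either C4 epimer serves). 1,1′-Thiocarbonyldiimidazole converts it into the C4 O-(imidazol-1-ylthiocarbonyl) derivative F9. Barton–McCombie reduction (Bu3SnH, AIBN, PhMe, 90 °C) gives the C4-methylene sulfur-bridged tricycle F10, which under the conditions of step 15 passes through 22 and rejoins the route at 23.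

Further compounds
F1 | step 13 | (2R,3S)-3-(benzyloxy)-2-[(methylsulfanyl)methyl]-2,3-dihydropyridin-4(1H)-one | O=C1C=CN[C@@H](CSC)[C@@H]1OCc2ccccc2
F2 | step 13 | tert-butyl (2R,3S)-3-(benzyloxy)-2-[(methylsulfanyl)methyl]-4-oxo-3,4-dihydropyridine-1(2H)-carboxylate | CC(C)(C)OC(=O)N1C=CC(=O)[C@@H](OCc2ccccc2)[C@@H]1CSC
F3 | step 13 | (3E,9R)-9-[(tert-butyldimethylsilyl)oxy]dodec-3-en-2-one | CC(=O)/C=C/CCCC[C@H](O[Si](C)(C)C(C)(C)C)CCC
F4 | step 13 | cis-fused N-Boc 3-(benzyloxy)-2-[(methylsulfanyl)methyl]-5-[(5R)-5-(TBS-oxy)octyl]octahydroquinoline-4,7-dione | C(c1ccccc1)O[C@@H]2C(=O)[C@H]3[C@@H](CCCC[C@H](O[Si](C)(C)C(C)(C)C)CCC)CC(=O)C[C@H]3N(C(=O)OC(C)(C)C)[C@H]2CSC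
F5 | step 13 | 4,7-bis(spiro-1,3-dithiolane) of F4 | C(c1ccccc1)O[C@@H]2C5(SCCS5)[C@H]3[C@@H](CCCC[C@H](O[Si](C)(C)C(C)(C)C)CCC)CC6(SCCS6)C[C@H]3N(C(=O)OC(C)(C)C)[C@H]2CSC
F6 | step 11 | 9-[(1Z,3E,9R)-2-bromo-9-[(tert-butyldimethylsilyl)oxy]dodeca-1,3-dien-1-yl]-9-borabicyclo[3.3.1]nonane | B1(C2CCCC1CCC2)/C=C(Br)/C=C/CCCC[C@H](O[Si](C)(C)C(C)(C)C)CCC
F7 | step 11 | tert-butyl{[(4R,9E)-11-bromododeca-9,11-dien-4-yl]oxy}dimethylsilane | C=C(Br)/C=C/CCCC[C@H](O[Si](C)(C)C(C)(C)C)CCC
F8 | step 14 | C4 alcohol of cycloadduct 20 (C4 configuration left open, either epimer) | C(c1ccccc1)O[C@@H]2C(O)[C@H]3[C@@H](CCCC[C@H](O[Si](C)(C)C(C)(C)C)CCC)C=C4C[C@H]3N(C(=O)OC(C)(C)C)[C@H]2CS4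
F9 | step 14 | C4 O-(1H-imidazol-1-ylthiocarbonyl) derivative of F8 | C(c1ccccc1)O[C@@H]2C(OC(=S)n5ccnc5)[C@H]3[C@@H](CCCC[C@H](O[Si](C)(C)C(C)(C)C)CCC)C=C4C[C@H]3N(C(=O)OC(C)(C)C)[C@H]2CS4
F10 | step 14 | C4-methylene analogue of cycloadduct 20 (C2–CH2–S–C7 bridge and C6=C7 retained) | C(c1ccccc1)O[C@@H]2C[C@H]3[C@@H](CCCC[C@H](O[Si](C)(C)C(C)(C)C)CCC)C=C4C[C@H]3N(C(=O)OC(C)(C)C)[C@H]2CS4
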